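## Retrosynthetic overview

1. The target is reached by thiolate O-demethylation of its methyl tetronate, which is cut at the C7–C8 diene bond (Suzuki–Miyaura) into an east (E)-vinyl iodide carrying the (Z)-ylidene methyl tetronate and a west (E)-furylvinyl pinacolboronate.
2. East: the (Z)-ylidene comes from a vinylogous aldol/E1cB dehydration of lithiated 4-methoxy-3-methylfuran-2(5H)-one on an (S)-α-methyl aldehyde; the (E)-vinyl iodide from Zr-catalysed carboalumination/iodination of a terminal alkyne; the chain from a Cu-catalysed Grignard–tosylate coupling.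
3. The single stereocentre is set by lipase desymmetrisation of achiral 2-methylpropane-1,3-diol; the acetylated arm becomes C1 (aldehyde), the free arm is extended.
4. West: furan-3,4-diyldimethanol; one arm becomes CH2–furyl by an sp3–sp2 Suzuki coupling, the other becomes CHO, then alkyne, then (E)-vinylboronate.
5. Rings: both furans are bought intact; the only ring built is the butenolide (thermal lactonisation of a γ-bromo-β-keto ester), made before the fragment couplings.

Assumption: Pseudomonas fluorescens lipase acetylates the pro-S hydroxymethyl arm of diol 1, giving the (S)-monoacetate.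

## Route

**East fragment**

Step 1
Reactants: 1 2-methylpropane-1,3-diol
Product: 2 (S)-3-hydroxy-2-methylpropyl acetate
Conditions: lipase (Pseudomonas fluorescens lipase, Amano AK), vinyl acetate (3 equiv), CHCl3, 25 °C, stopped at ca. 35% diacetate; filter, chromatograph cold
Reagents that add atoms: vinyl acetate, CC(=O)OC=C
Why: Lipase-catalysed irreversible transesterification desymmetrises the prochiral diol at the pro-S arm, and the slower second acetylation removes mainly the minor (R)-monoacetate (coupled kinetic resolution), so the only stereocentre is set in ≥98% ee.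

Step 2
Reactants: 2 (S)-3-hydroxy-2-methylpropyl acetate
Product: 3 (R)-3-(acetyloxy)-2-methylpropyl 4-methylbenzenesulfonate
Conditions: TsCl, pyridine, CH2Cl2, 0 °C, run at once
Reagents that add atoms: 4-toluenesulfonyl chloride (TsCl), Cc1ccc(cc1)S(=O)(=O)Cl
Why: O-Sulfonylation of the free primary alcohol freezes the 1,3-acyl migration that would racemise 2; no bond at the stereocentre is touched, and the descriptor becomes R only through CIP priorities.

Step 3
Reactants: 3 (R)-3-(acetyloxy)-2-methylpropyl 4-methylbenzenesulfonate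
Product: 4 (R)-3-hydroxy-2-methylpropyl 4-methylbenzenesulfonate
Conditions: K2CO3 (0.2 equiv), MeOH, 0 °C, 1 h
Reagents that add atoms: none
Why: Base-catalysed transesterification (methanolysis) of the acetate is far faster at 0 °C than SN2 attack or 4-exo-tet oxetane closure at the β-branched tosylate.

Step 4
Reactants: 4 (R)-3-hydroxy-2-methylpropyl 4-methylbenzenesulfonate
Product: 5 (R)-3-[(tert-butyldimethylsilyl)oxy]-2-methylpropyl 4-methylbenzenesulfonate
Conditions: TBSCl, imidazole, CH2Cl2, 0 °C to 25 °C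
Reagents that add atoms: tert-butyldimethylsilyl chloride (TBSCl), CC(C)(C)[Si](C)(C)Cl
Why: Imidazole-promoted silylation masks the future C1 oxygen as a Grignard-stable TBS ether.

Step 5
Reactants: 5 (R)-3-[(tert-butyldimethylsilyl)oxy]-2-methylpropyl 4-methylbenzenesulfonate; 6 4-bromo-1-(trimethylsilyl)but-1-yne
Product: 8 (S)-tert-butyldimethyl{[2-methyl-7-(trimethylsilyl)hept-6-yn-1-yl]oxy}silane, via Grignard reagent 7 (not isolated)
Conditions: 6 (2 equiv), Mg turnings, THF, 40 °C; then 5, Li2CuCl4 (5 mol%), THF, −78 °C to 25 °C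
Reagents that add atoms: none
Why: Copper-catalysed Grignard–tosylate cross-coupling (Kochi–Schlosser type) forms the C3–C4 sp3–sp3 bond by displacement at the primary carbon, so the adjacent stereocentre is untouched and the silyl groups are inert.

Step 6
Reactants: 8 (S)-tert-butyldimethyl{[2-methyl-7-(trimethylsilyl)hept-6-yn-1-yl]oxy}silane
Product: 9 (S)-tert-butyldimethyl[(2-methylhept-6-yn-1-yl)oxy]silane
Conditions: K2CO3 (0.3 equiv), MeOH, 25 °C
Reagents that add atoms: none
Why: Methanolytic protodesilylation cleaves only the alkynyl C–Si bond; the TBS ether survives carbonate in methanol.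

Step 7
Reactants: 9 (S)-tert-butyldimethyl[(2-methylhept-6-yn-1-yl)oxy]silane
Product: 11 tert-butyl{[(2S,6E)-7-iodo-2,6-dimethylhept-6-en-1-yl]oxy}dimethylsilane, via alkenylalane 10 (not isolated)
Conditions: Me3Al (2.5 equiv), Cp2ZrCl2 (0.25 equiv), CH2Cl2, 0 °C to 25 °C; then I2, THF, −30 °C to 0 °C
Reagents that add atoms: trimethylaluminium, C[Al](C)C; iodine, II
Why: Negishi zirconium-catalysed carboalumination adds Me and Al syn across the terminal alkyne with Me on the internal carbon, and iodinolysis of the C–Al bond with retention gives the (E)-trisubstituted vinyl iodide.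

Step 8
Reactants: 11 tert-butyl{[(2S,6E)-7-iodo-2,6-dimethylhept-6-en-1-yl]oxy}dimethylsilane
Product: 12 (2S,6E)-7-iodo-2,6-dimethylhept-6-en-1-ol
Conditions: TBAF, THF, 0 °C to 25 °C
Reagents that add atoms: none
Why: Fluoride-driven desilylation (strong Si–F bond) frees the primary alcohol; the vinyl iodide is inert.

Step 9
Reactants: 12 (2S,6E)-7-iodo-2,6-dimethylhept-6-en-1-ol
Product: 13 (2S,6E)-7-iodo-2,6-dimethylhept-6-enal
Conditions: Dess–Martin periodinane, NaHCO3, CH2Cl2, 0 °C to 25 °C; used crude the same day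
Reagents that add atoms: none
Why: Buffered Dess–Martin oxidation is non-enolising, so the α-methyl aldehyde forms without epimerisation.

**Tetronate**

Step 10
Reactants: 14 ethyl 2-methyl-3-oxobutanoate
Product: 16 ethyl 4-bromo-2-methyl-3-oxobutanoate (racemic), via alpha-bromo keto ester 15 (not isolated)
Conditions: Br2 (1.0 equiv), CHCl3, 0 °C to 25 °C, 16 h in a closed flask; evaporate
Reagents that add atoms: bromine, BrBr
Why: Electrophilic α-bromination of the β-keto ester gives the 2-bromo compound first, which the retained HBr equilibrates to the more stable γ-bromo isomer.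

Step 11
Reactants: 16 ethyl 4-bromo-2-methyl-3-oxobutanoate
Product: 17 4-hydroxy-3-methylfuran-2(5H)-one (3-methyltetronic acid)
Conditions: neat, 120–130 °C (EtBr distils off); recrystallise
Reagents that add atoms: none
Why: Thermal lactonisation: the ester carbonyl oxygen displaces the primary bromide (5-exo-tet) and the O-ethyl lactonium loses bromoethane, building the butenolide ring.

Step 12
Reactants: 17 4-hydroxy-3-methylfuran-2(5H)-one
Product: 18 4-methoxy-3-methylfuran-2(5H)-one
Conditions: Me2SO4, K2CO3, acetone, reflux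
Reagents that add atoms: dimethyl sulfate, COS(=O)(=O)OC
Why: O-Alkylation of the tetronate anion (a vinylogous carboxylate) by the hard electrophile gives the 4-O-methyl vinylogous ester.

**East fragment plus tetronate**

Step 13
Reactants: 18 4-methoxy-3-methylfuran-2(5H)-one; 13 (2S,6E)-7-iodo-2,6-dimethylhept-6-enal
Product: 20 5-[(2S,6E)-1-hydroxy-7-iodo-2,6-dimethylhept-6-en-1-yl]-4-methoxy-3-methylfuran-2(5H)-one (diastereomer mixture at C5 and the carbinol carbon), via lithium dienolate 19 (not isolated)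
Conditions: 18 (1.2 equiv), LiN(i-Pr)2, THF, −78 °C; then 13, −78 °C; AcOH quench at −78 °C
Reagents that add atoms: none
Why: Vinylogous aldol addition: the C5-lithiated methyl tetronate adds to the aldehyde faster than it enolises it at −78 °C, so the α-stereocentre is kept; the two new centres are uncontrolled and are destroyed in step 14.

Step 14
Reactants: 20 5-[(2S,6E)-1-hydroxy-7-iodo-2,6-dimethylhept-6-en-1-yl]-4-methoxy-3-methylfuran-2(5H)-one
Product: 22 (5Z)-5-[(2S,6E)-7-iodo-2,6-dimethylhept-6-en-1-ylidene]-4-methoxy-3-methylfuran-2(5H)-one, via mesylate 21 (not isolated)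
Conditions: MsCl, Et3N, CH2Cl2, 0 °C; then DBU, 0 °C to 25 °C; minor E isomer removed by chromatography
Reagents that add atoms: none
Why: Mesylation then E1cB elimination through the extended dienolate gives the ylidene, and the Z isomer (alkyl chain cis to the ring oxygen, away from the 4-OMe) is the thermodynamically favoured product.

**West fragment**

Step 15
Reactants: 23 furan-3,4-diyldimethanol
Product: 25 [4-({[tert-butyl(dimethyl)silyl]oxy}methyl)furan-3-yl]methanol, via sodium monoalkoxide 24 (not isolated)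
Conditions: NaH (1.0 equiv), THF, 0 °C to 25 °C; then TBSCl (1.0 equiv), 25 °C
Reagents that add atoms: tert-butyldimethylsilyl chloride (TBSCl), CC(C)(C)[Si](C)(C)Cl
Why: Monosilylation of the symmetrical diol through its sparingly soluble monosodium alkoxide (McDougal protocol) favours the mono-TBS ether.

Step 16
Reactants: 25 [4-({[tert-butyl(dimethyl)silyl]oxy}methyl)furan-3-yl]methanol
Product: 26 {[4-(bromomethyl)furan-3-yl]methoxy}(tert-butyl)dimethylsilane
Conditions: CBr4, PPh3, CH2Cl2, 0 °C; short silica plug, used at once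
Reagents that add atoms: carbon tetrabromide, BrC(Br)(Br)Br
Why: The Appel reaction converts the primary furylmethyl alcohol to the bromide under neutral conditions that spare the TBS ether and the furan.

Step 17
Reactants: 26 {[4-(bromomethyl)furan-3-yl]methoxy}(tert-butyl)dimethylsilane; 27 furan-3-ylboronic acid
Product: 28 tert-butyl{[4-(furan-3-ylmethyl)furan-3-yl]methoxy}dimethylsilane
Conditions: 27 (1.5 equiv), Pd(PPh3)4 (5 mol%), Na2CO3 (2 M aq), DME, 80 °C
Reagents that add atoms: none
Why: sp3–sp2 Suzuki–Miyaura coupling: the benzylic-type bromide adds rapidly to zerovalent palladium, has no β-hydrogen, and transmetallation/reductive elimination gives the difurylmethane.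

Step 18
Reactants: 28 tert-butyl{[4-(furan-3-ylmethyl)furan-3-yl]methoxy}dimethylsilane
Product: 29 [4-(furan-3-ylmethyl)furan-3-yl]methanol
Conditions: TBAF, THF, 0 °C to 25 °C
Reagents that add atoms: none
Why: Fluoride desilylation is neutral to basic, so both acid-sensitive furans survive.

Step 19
Reactants: 29 [4-(furan-3-ylmethyl)furan-3-yl]methanol
Product: 30 4-(furan-3-ylmethyl)furan-3-carbaldehyde
Conditions: MnO2 (10 equiv), CH2Cl2, 25 °C
Reagents that add atoms: none
Why: MnO2 selectively oxidises the heterobenzylic alcohol to the aldehyde without over-oxidation or attack on the furan rings.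

Step 20
Reactants: 30 4-(furan-3-ylmethyl)furan-3-carbaldehyde
Product: 31 3-ethynyl-4-(furan-3-ylmethyl)furan
Conditions: dimethyl (1-diazo-2-oxopropyl)phosphonate, K2CO3, MeOH, 0 °C to 25 °C
Reagents that add atoms: dimethyl (1-diazo-2-oxopropyl)phosphonate, COP(=O)(OC)C(=[N+]=[N-])C(C)=O
Why: Seyferth–Gilbert homologation in the Ohira–Bestmann form converts the non-enolisable aldehyde into the terminal alkyne under mild base.

Step 21
Reactants: 31 3-ethynyl-4-(furan-3-ylmethyl)furan
Product: 32 2-{(E)-2-[4-(furan-3-ylmethyl)furan-3-yl]ethenyl}-4,4,5,5-tetramethyl-1,3,2-dioxaborolane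
Conditions: pinacolborane (1.5 equiv), Cp2Zr(H)Cl (10 mol%), Et3N (10 mol%), CH2Cl2, 25–50 °C
Reagents that add atoms: pinacolborane, CC1(C)OBOC1(C)C
Why: Zirconium-catalysed hydroboration adds H–B syn and anti-Markovnikov across the terminal alkyne, giving only the (E)-vinylboronate.

**Fragment union and end game**

Step 22
Reactants: 22 (5Z)-5-[(2S,6E)-7-iodo-2,6-dimethylhept-6-en-1-ylidene]-4-methoxy-3-methylfuran-2(5H)-one; 32 2-{(E)-2-[4-(furan-3-ylmethyl)furan-3-yl]ethenyl}-4,4,5,5-tetramethyl-1,3,2-dioxaborolane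
Product: 33 (5Z)-5-[(2S,6E,8E)-9-[4-(furan-3-ylmethyl)furan-3-yl]-2,6-dimethylnona-6,8-dien-1-ylidene]-4-methoxy-3-methylfuran-2(5H)-one
Conditions: 32 (1.2 equiv), Pd(dppf)Cl2 (5 mol%), K3PO4 (3 M aq, 3 equiv), THF, degassed, dark, 25–40 °C
Reagents that add atoms: none
Why: Suzuki–Miyaura coupling of vinyl iodide and vinylboronate proceeds with retention at both partners, giving the (6E,8E)-diene; the mild phosphate base spares the lactone and the allylic stereocentre.

Step 23
Reactants: 33 (5Z)-5-[(2S,6E,8E)-9-[4-(furan-3-ylmethyl)furan-3-yl]-2,6-dimethylnona-6,8-dien-1-ylidene]-4-methoxy-3-methylfuran-2(5H)-one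
Product: 34 (5Z)-5-[(2S,6E,8E)-9-[4-(furan-3-ylmethyl)furan-3-yl]-2,6-dimethylnona-6,8-dien-1-ylidene]-4-hydroxy-3-methylfuran-2(5H)-one (CNP0288126.1)
Conditions: NaSEt (4 equiv), DMF, 25–45 °C, argon, dark; then cold 0.5 M HCl to pH 3, rapid extraction
Reagents that add atoms: none
Why: SN2 O-demethylation by the soft thiolate at the methyl group of the vinylogous methyl ester releases the tetronate without the strong acids that would destroy the furyl diene.

## Compound list

1 | 2-methylpropane-1,3-diol | CC(CO)CO | starting material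
2 | (S)-3-hydroxy-2-methylpropyl acetate | CC(=O)OC[C@@H](C)CO | intermediate
3 | (R)-3-(acetyloxy)-2-methylpropyl 4-methylbenzenesulfonate | CC(=O)OC[C@@H](C)COS(=O)(=O)c1ccc(C)cc1 | intermediate
4 | (R)-3-hydroxy-2-methylpropyl 4-methylbenzenesulfonate | OC[C@@H](C)COS(=O)(=O)c1ccc(C)cc1 | intermediate
5 | (R)-3-[(tert-butyldimethylsilyl)oxy]-2-methylpropyl 4-methylbenzenesulfonate | CC(C)(C)[Si](C)(C)OC[C@@H](C)COS(=O)(=O)c1ccc(C)cc1 | intermediate
6 | 4-bromo-1-(trimethylsilyl)but-1-yne | C[Si](C)(C)C#CCCBr | starting material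
7 | [4-(trimethylsilyl)but-3-yn-1-yl]magnesium bromide | C[Si](C)(C)C#CCC[Mg]Br | intermediate
8 | (S)-tert-butyldimethyl{[2-methyl-7-(trimethylsilyl)hept-6-yn-1-yl]oxy}silane | CC(C)(C)[Si](C)(C)OC[C@@H](C)CCCC#C[Si](C)(C)C | intermediate
9 | (S)-tert-butyldimethyl[(2-methylhept-6-yn-1-yl)oxy]silane | CC(C)(C)[Si](C)(C)OC[C@@H](C)CCCC#C | intermediate
10 | [(1E,6S)-7-[(tert-butyldimethylsilyl)oxy]-2,6-dimethylhept-1-en-1-yl]dimethylalane | CC(C)(C)[Si](C)(C)OC[C@@H](C)CCC/C(C)=C/[Al](C)C | intermediate
11 | tert-butyl{[(2S,6E)-7-iodo-2,6-dimethylhept-6-en-1-yl]oxy}dimethylsilane | CC(C)(C)[Si](C)(C)OC[C@@H](C)CCC/C(C)=C/I | intermediate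
12 | (2S,6E)-7-iodo-2,6-dimethylhept-6-en-1-ol | OC[C@@H](C)CCC/C(C)=C/I | intermediate
13 | (2S,6E)-7-iodo-2,6-dimethylhept-6-enal | O=C[C@@H](C)CCC/C(C)=C/I | intermediate
14 | ethyl 2-methyl-3-oxobutanoate | CCOC(=O)C(C)C(C)=O | starting material
15 | ethyl 2-bromo-2-methyl-3-oxobutanoate (racemic) | CCOC(=O)C(C)(Br)C(C)=O | intermediate
16 | ethyl 4-bromo-2-methyl-3-oxobutanoate (racemic) | CCOC(=O)C(C)C(=O)CBr | intermediate
17 | 4-hydroxy-3-methylfuran-2(5H)-one | CC1=C(O)COC1=O | intermediate
18 | 4-methoxy-3-methylfuran-2(5H)-one | COC1=C(C)C(=O)OC1 | intermediate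
19 | lithium 4-methoxy-3-methylfuran-2-olate | [Li+].[O-]c1occ(OC)c1C | intermediate
20 | 5-[(2S,6E)-1-hydroxy-7-iodo-2,6-dimethylhept-6-en-1-yl]-4-methoxy-3-methylfuran-2(5H)-one (mixture at C5 and carbinol carbon) | COC1=C(C)C(=O)OC1C(O)[C@@H](C)CCC/C(C)=C/I | intermediate
21 | (2S,6E)-7-iodo-1-(3-methoxy-4-methyl-5-oxo-2,5-dihydrofuran-2-yl)-2,6-dimethylhept-6-en-1-yl methanesulfonate (mixture at the same two centres) | COC1=C(C)C(=O)OC1C(OS(C)(=O)=O)[C@@H](C)CCC/C(C)=C/I | intermediate
22 | (5Z)-5-[(2S,6E)-7-iodo-2,6-dimethylhept-6-en-1-ylidene]-4-methoxy-3-methylfuran-2(5H)-one | CC1=C(OC)/C(=C/[C@@H](C)CCC/C(C)=C/I)OC1=O | intermediate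
23 | furan-3,4-diyldimethanol | OCc1cocc1CO | starting material
24 | sodium [4-(hydroxymethyl)furan-3-yl]methanolate | [Na+].[O-]Cc1cocc1CO | intermediate
25 | [4-({[tert-butyl(dimethyl)silyl]oxy}methyl)furan-3-yl]methanol | CC(C)(C)[Si](C)(C)OCc1cocc1CO | intermediate
26 | {[4-(bromomethyl)furan-3-yl]methoxy}(tert-butyl)dimethylsilane | CC(C)(C)[Si](C)(C)OCc1cocc1CBr | intermediate
27 | furan-3-ylboronic acid | OB(O)c1ccoc1 | starting material
28 | tert-butyl{[4-(furan-3-ylmethyl)furan-3-yl]methoxy}dimethylsilane | CC(C)(C)[Si](C)(C)OCc1cocc1Cc1ccoc1 | intermediate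
29 | [4-(furan-3-ylmethyl)furan-3-yl]methanol | OCc1cocc1Cc1ccoc1 | intermediate
30 | 4-(furan-3-ylmethyl)furan-3-carbaldehyde | O=Cc1cocc1Cc1ccoc1 | intermediate
31 | 3-ethynyl-4-(furan-3-ylmethyl)furan | C#Cc1cocc1Cc1ccoc1 | intermediate
32 | 2-{(E)-2-[4-(furan-3-ylmethyl)furan-3-yl]ethenyl}-4,4,5,5-tetramethyl-1,3,2-dioxaborolane | CC1(C)OB(/C=C/c2cocc2Cc2ccoc2)OC1(C)C | intermediate
33 | (5Z)-5-[(2S,6E,8E)-9-[4-(furan-3-ylmethyl)furan-3-yl]-2,6-dimethylnona-6,8-dien-1-ylidene]-4-methoxy-3-methylfuran-2(5H)-one | CC1=C(OC)/C(=C/[C@@H](C)CCC/C(C)=C/C=C/c2cocc2Cc2ccoc2)OC1=O | intermediate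
34 | (5Z)-5-[(2S,6E,8E)-9-[4-(furan-3-ylmethyl)furan-3-yl]-2,6-dimethylnona-6,8-dien-1-ylidene]-4-hydroxy-3-methylfuran-2(5H)-one | CC1=C(O)/C(=C/[C@@H](C)CCC/C(C)=C/C=C/c2cocc2Cc2ccoc2)OC1=O | target

## Step count and risks

Total step count: 23.
Longest linear sequence: 13 steps (steps 1–9, 13, 14, 22, 23). The west branch is 7 steps to 32 and the tetronate branch 3 steps to 18.

Three steps most likely to fail:

**Step 14** (risk: E/Z mixture at the ylidene, and base-induced erosion of the allylic stereocentre under DBU). The fallback sets out from 18, with aldehyde 13 as partner, and comes back to the route at 22. It makes the ylidene in one Horner–Wadsworth–Emmons operation instead of aldol plus elimination. Lithium dienolate 19, generated from 18 as in step 13, is brominated with 1,2-dibromo-1,1,2,2-tetrachloroethane (THF, −78 °C) to give racemic 5-bromo-4-methoxy-3-methylfuran-2(5H)-one F1. A Michaelis–Arbuzov reaction with P(OEt)3 (neat, 100 °C) gives diethyl (3-methoxy-4-methyl-5-oxo-2,5-dihydrofuran-2-yl)phosphonate F2. LiN(SiMe3)2 (THF, −78 °C) gives lithium 5-(diethoxyphosphoryl)-4-methoxy-3-methylfuran-2-olate F3, which condenses with 13 (−78 °C to 0 °C) to give 22 directly without DBU. Any E isomer is equilibrated to Z with a trace of iodine in daylight.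

**Step 17** (risk: the furylmethyl bromide 26 is labile, and hydrolysis or protodeboronation can compete with the sp3–sp2 coupling). The fallback sets out from 25 and comes back to the route at 28. It builds the CH2 bridge by carbonyl addition and deoxygenation. MnO2 (CH2Cl2, 25 °C) oxidises 25 to 4-{[(tert-butyldimethylsilyl)oxy]methyl}furan-3-carbaldehyde F4. Furan-3-yllithium F5 (3-bromofuran, n-BuLi, THF, kept below −70 °C) adds to F4 to give racemic (4-{[(tert-butyldimethylsilyl)oxy]methyl}furan-3-yl)(furan-3-yl)methanol F6. Ionic hydrogenation (Et3SiH, BF3·OEt2, CH2Cl2, −78 °C) removes the doubly heterobenzylic hydroxyl to give 28.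

**Step 23** (risk: the furyl triene may not survive thiolate demethylation and the acidic work-up at the last stage). The fallback sets out from 22 and comes back to the route at 34. It reverses the order of the last two operations. The robust iodide 22 is demethylated first (LiCl, DMSO, 90 °C; then dilute HCl) to give (5Z)-4-hydroxy-5-[(2S,6E)-7-iodo-2,6-dimethylhept-6-en-1-ylidene]-3-methylfuran-2(5H)-one F7. F7 is then coupled as its potassium salt, formed in the flask, with 32 (Pd(dppf)Cl2, K3PO4 4 equiv, THF/H2O, 40 °C), and buffered acidification to pH 3 gives 34.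

## Further compounds

F1 | step 14 | 5-bromo-4-methoxy-3-methylfuran-2(5H)-one (racemic) | COC1=C(C)C(=O)OC1Br
F2 | step 14 | diethyl (3-methoxy-4-methyl-5-oxo-2,5-dihydrofuran-2-yl)phosphonate (racemic) | CCOP(=O)(OCC)C1OC(=O)C(C)=C1OC
F3 | step 14 | lithium 5-(diethoxyphosphoryl)-4-methoxy-3-methylfuran-2-olate | [Li+].[O-]c1oc(P(=O)(OCC)OCC)c(OC)c1C
F4 | step 17 | 4-{[(tert-butyldimethylsilyl)oxy]methyl}furan-3-carbaldehyde | CC(C)(C)[Si](C)(C)OCc1cocc1C=O
F5 | step 17 | furan-3-yllithium | [Li]c1ccoc1
F6 | step 17 | (4-{[(tert-butyldimethylsilyl)oxy]methyl}furan-3-yl)(furan-3-yl)methanol (racemic) | CC(C)(C)[Si](C)(C)OCc1cocc1C(O)c1ccoc1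
F7 | step 23 | (5Z)-4-hydroxy-5-[(2S,6E)-7-iodo-2,6-dimethylhept-6-en-1-ylidene]-3-methylfuran-2(5H)-one | CC1=C(O)/C(=C/[C@@H](C)CCC/C(C)=C/I)OC1=O
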